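**Retrosynthetic overview**
1. Side-chain carbons are numbered C1' (benzylic CH2) to C15'. The key disconnection is the C4'–C3' bond, between the homoallylic CH2 of a C16 left half (C4'–C15') and the methyl-bearing alkene carbon C3' of the aryl half.
2. Enabling feature: the phenol oxygen on arene C1 is ortho to the side chain and 1,5 to C3' (O–C1(ar)–C2(ar)–C1'–C2'=C3'). Joining O to C3' gives a temporary 4H-chromene (4H-pyran) ring in which C3' is an α-oxygenated alkenyl carbon; once metalated it is a carbenoid. A cuprate 1,2-metallate rearrangement then delivers the left half to C3' and expels the phenoxide (ring opening), and MeI leaves the (E)-alkene, the C3' methyl and the free phenol in one operation.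
3. Aryl half: methylhydroquinone → mono-TIPS ether → orthoacrylate/Claisen annulation to the dihydrocoumarin (the only ring made in the route; the arene is bought) → ketene acetal phosphate → 2-stannyl-4H-chromene.
4. Left half: geraniol → Sharpless epoxidation (sets C11' as S) → epoxy chloride → tertiary propargylic alcohol → TES ether → hydrozirconation/Pd alkenyl–allyl coupling with a C6 (E)-allylic dibromide (C8'–C9' bond, skipped E,E-diene) → iodide.
5. End game: fragment union with opening of the pyran ring, then global desilylation.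

Key step: step 13

Remark: cyclopentadienyl ligands are written σ-bonded and organometallic intermediates as monomers in the SMILES; all four starting materials (1, 3, 8, 11) are taken to be commercial.

**Route**

Step 1
Reactants: 1 2-methylbenzene-1,4-diol (methylhydroquinone)
Product: 2 2-methyl-4-(triisopropylsilyloxy)phenol
Conditions: TIPSCl (1.0 equiv), imidazole, DMF, 0 °C
Reagents that add atoms: chlorotriisopropylsilane, CC(C)[Si](Cl)(C(C)C)C(C)C
Why: Imidazole-mediated silyl ether formation with a bulky chlorosilane should favour the unhindered C4 hydroxyl over the C1 hydroxyl that is flanked by the methyl group, and the minor regioisomer and bis-ether are removed by chromatography.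

Step 2
Reactants: 2 2-methyl-4-(triisopropylsilyloxy)phenol; 3 3,3,3-triethoxyprop-1-ene (triethyl orthoacrylate)
Product: 5 8-methyl-6-(triisopropylsilyloxy)chroman-2-one, via 2,2-diethoxychroman ortho ester 4 (not isolated)
Conditions: PivOH (cat.), PhMe, reflux (−EtOH); then 1 M HCl, THF, rt
Reagents that add atoms: water, O
Why: Acid-catalysed phenol exchange on the orthoacrylate followed by aromatic Claisen rearrangement (orthoacrylate dihydrocoumarin annulation) can rearomatise only at the single free ortho carbon (the other ortho carbon carries the methyl group, the para carbon the silyloxy group), the phenol then closes the six-membered ring on the ketene acetal carbon, and mild acid hydrolysis of the ortho ester gives the lactone.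

Step 3
Reactants: 5 8-methyl-6-(triisopropylsilyloxy)chroman-2-one
Product: 6 diphenyl 8-methyl-6-(triisopropylsilyloxy)-4H-chromen-2-yl phosphate
Conditions: KHMDS, (PhO)2P(O)Cl, HMPA, THF, −78 °C (base added last)
Reagents that add atoms: diphenyl chlorophosphate, O=P(Cl)(Oc1ccccc1)Oc1ccccc1
Why: Ketene acetal phosphate formation by in situ O-phosphorylation of the potassium lactone enolate at −78 °C should outrun ring opening of the aryl ester enolate to a ketene.

Step 4
Reactants: 6 diphenyl 8-methyl-6-(triisopropylsilyloxy)-4H-chromen-2-yl phosphate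
Product: 7 trimethyl[8-methyl-6-(triisopropylsilyloxy)-4H-chromen-2-yl]stannane
Conditions: Me3SnSnMe3, Pd(PPh3)4 (5 mol %), LiCl, THF, reflux
Reagents that add atoms: hexamethylditin, C[Sn](C)(C)[Sn](C)(C)C
Why: Pd(0)-catalysed stannylation of lactone-derived ketene acetal phosphates (oxidative addition into the C–OP bond, Sn–Sn transmetalation, reductive elimination) is a known entry to cyclic α-alkoxy alkenylstannanes and touches neither the silyl ether nor the arene.

Step 5
Reactants: 8 5-bromo-2-methylpent-2-ene
Product: 9 (2E)-5-bromo-2-methylpent-2-en-1-ol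
Conditions: SeO2 (cat.), t-BuOOH, salicylic acid (cat.), CH2Cl2, rt
Reagents that add atoms: tert-butyl hydroperoxide, CC(C)(C)OO
Why: Catalytic SeO2/t-BuOOH allylic oxidation (ene reaction, then [2,3]-sigmatropic shift) hydroxylates a trisubstituted alkene at the methyl group trans to the chain, which gives the E allylic alcohol and leaves the primary bromide untouched.

Step 6
Reactants: 9 (2E)-5-bromo-2-methylpent-2-en-1-ol
Product: 10 (2E)-1,5-dibromo-2-methylpent-2-ene
Conditions: CBr4, PPh3, CH2Cl2, 0 °C
Reagents that add atoms: carbon tetrabromide, BrC(Br)(Br)Br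
Why: Appel bromination converts the primary allylic alcohol into the bromide under neutral conditions without allylic transposition or loss of the E geometry.

Step 7
Reactants: 11 geraniol, (2E)-3,7-dimethylocta-2,6-dien-1-ol
Product: 12 [(2S,3S)-3-methyl-3-(4-methylpent-3-en-1-yl)oxiran-2-yl]methanol ((2S,3S)-2,3-epoxygeraniol)
Conditions: Ti(OiPr)4 (cat.), L-(+)-diethyl tartrate (cat.), t-BuOOH, 4 Å MS, CH2Cl2, −20 °C
Reagents that add atoms: tert-butyl hydroperoxide, CC(C)(C)OO
Why: Catalytic Sharpless asymmetric epoxidation oxidises only the allylic alcohol double bond, and with L-(+)-tartrate the oxygen is delivered to the face that gives the (2S,3S) epoxide, which fixes the future tertiary carbinol carbon C11' as S.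

Step 8
Reactants: 12 (2S,3S)-2,3-epoxygeraniol
Product: 13 (2R,3S)-2-(chloromethyl)-3-methyl-3-(4-methylpent-3-en-1-yl)oxirane
Conditions: PPh3, CCl4, NaHCO3, reflux
Reagents that add atoms: carbon tetrachloride, ClC(Cl)(Cl)Cl
Why: Appel chlorination replaces the primary hydroxyl by chloride and leaves the epoxide and both stereocentres untouched (the C2 descriptor becomes R only through the CIP priority of CH2Cl).

Step 9
Reactants: 13 (2R,3S)-2-(chloromethyl)-3-methyl-3-(4-methylpent-3-en-1-yl)oxirane
Product: 14 (3S)-3,7-dimethyloct-6-en-1-yn-3-ol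
Conditions: LDA (3.3 equiv), THF, −78 → 0 °C; H2O
Reagents that add atoms: none
Why: Base-induced double elimination of a 2,3-epoxy chloride (Takano–Yadav propargylic alcohol synthesis) opens the epoxide by deprotonation next to chlorine and then loses HCl to give the alkyne, and because the C3–O bond is never broken the tertiary centre is retained as S.

Step 10
Reactants: 14 (3S)-3,7-dimethyloct-6-en-1-yn-3-ol
Product: 15 {[(3S)-3,7-dimethyloct-6-en-1-yn-3-yl]oxy}triethylsilane
Conditions: TESOTf, 2,6-lutidine, CH2Cl2, −78 → 0 °C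
Reagents that add atoms: triethylsilyl triflate, CC[Si](CC)(CC)OS(=O)(=O)C(F)(F)F
Why: Silylation of a tertiary alcohol with a silyl triflate and 2,6-lutidine is standard and masks the hydroxyl for the organometallic steps that follow.

Step 11
Reactants: 15 {[(3S)-3,7-dimethyloct-6-en-1-yn-3-yl]oxy}triethylsilane; 10 (2E)-1,5-dibromo-2-methylpent-2-ene
Product: 17 (3E,6E,8S)-1-bromo-4,8,12-trimethyl-8-(triethylsilyloxy)trideca-3,6,11-triene, via alkenylzirconocene chloride 16 (not isolated)
Conditions: Cp2Zr(H)Cl (1.1 equiv), THF, rt; then 10, Pd(PPh3)4 (5 mol %), THF, rt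
Reagents that add atoms: none
Why: Hydrozirconation (Schwartz reagent) adds H–Zr syn with zirconium on the terminal carbon to give the (E)-alkenylzirconocene, and Pd(0)-catalysed alkenyl–allyl cross-coupling (Negishi-type 1,4-diene synthesis) forms the C8'–C9' bond at the unsubstituted allyl terminus with retention of both alkene geometries, while the primary homoallylic bromide does not undergo oxidative addition.

Step 12
Reactants: 17 (3E,6E,8S)-1-bromo-4,8,12-trimethyl-8-(triethylsilyloxy)trideca-3,6,11-triene
Product: 18 (3E,6E,8S)-1-iodo-4,8,12-trimethyl-8-(triethylsilyloxy)trideca-3,6,11-triene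
Conditions: NaI, NaHCO3 (cat.), acetone, reflux, dark
Reagents that add atoms: sodium iodide, [Na+].[I-]
Why: Finkelstein halide exchange (SN2) at the unhindered primary carbon gives the iodide needed for clean lithium–iodine exchange.

Step 13
Reactants: 18 (3E,6E,8S)-1-iodo-4,8,12-trimethyl-8-(triethylsilyloxy)trideca-3,6,11-triene; 7 trimethyl[8-methyl-6-(triisopropylsilyloxy)-4H-chromen-2-yl]stannane
Product: 23 2-[(2E,6E,9E,11S)-3,7,11,15-tetramethyl-11-(triethylsilyloxy)hexadeca-2,6,9,14-tetraen-1-yl]-6-methyl-4-(triisopropylsilyloxy)phenol, via alkyllithium 19 (not isolated), via 2-lithio-4H-chromene 20 (not isolated), via mixed lithium cuprate 21 (not isolated), via alkenylcopper phenoxide 22 (not isolated)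
Conditions: 18, t-BuLi (2.0 equiv), Et2O, −78 °C; 7, MeLi (0.98 equiv), THF, −78 °C; combine, CuBr·SMe2 (1.0 equiv), −78 → 0 °C; MeI, 0 °C → rt; aq. NH4Cl
Reagents that add atoms: iodomethane, CI
Why: Proposed new method: tin–lithium exchange converts 7 into the α-aryloxy alkenyllithium 20, which with alkyllithium 19 and CuBr·SMe2 gives the mixed cuprate 21, in which C3' carries both copper and the ring oxygen and is therefore a carbenoid; on warming, the alkyl group shifts from copper to C3' (1,2-metallate rearrangement) while the phenoxide leaves in the plane of the double bond, which forms the C4'–C3' bond and opens the pyran ring to alkenylcopper 22, and MeI then alkylates 22. The closest known reaction type is the 1,2-metallate rearrangement of cuprates of 5-lithio-2,3-dihydrofuran and 6-lithio-3,4-dihydro-2H-pyran followed by alkylation of the alkenylcopper, the basis of an iterative synthesis of (E)-trisubstituted alkenes in isoprenoid chains from homoallylic iodides; a 4H-chromene has not been used in it, but its aryloxide is a better leaving group than an alkoxide and the benzo-fused six-membered ring offers the same in-plane geometry. No ring is closed (the temporary pyran ring is opened at O1–C2) and no stereocentre is formed. The geometry of the new trisubstituted alkene is controlled by the ring and by the stereospecificity of both events: migration goes with inversion at C3', so the alkyl group ends up trans and copper cis to C1', and methylation goes with retention, which should give only the 2'E isomer. The step needs transfer of the C16 alkyl group and of no other carbon ligand, which is secured by equimolar 19, 20 and copper, sub-stoichiometric MeLi and exact consumption of t-BuLi at −78 °C, and it needs C- rather than O-methylation, which is secured by the low reactivity of a hindered lithium phenoxide towards MeI in ether solvents at 0 °C. The two silyl ethers and the skipped diene are inert to organolithium and organocopper reagents at these temperatures.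

Step 14
Reactants: 23 2-[(2E,6E,9E,11S)-3,7,11,15-tetramethyl-11-(triethylsilyloxy)hexadeca-2,6,9,14-tetraen-1-yl]-6-methyl-4-(triisopropylsilyloxy)phenol
Product: 24 2-[(2E,6E,9E,11S)-11-hydroxy-3,7,11,15-tetramethylhexadeca-2,6,9,14-tetraen-1-yl]-6-methylbenzene-1,4-diol (CNP0297794.1)
Conditions: TBAF, AcOH (1:1), degassed THF, rt → 40 °C, Ar; aq. Na2S2O4 wash
Reagents that add atoms: none
Why: Fluoride-mediated desilylation cleaves the aryl triisopropylsilyl ether and the tertiary triethylsilyl ether without strong acid, so the tertiary allylic alcohol cannot ionise, and exclusion of air with a reductive wash keeps the hydroquinone from oxidising to the quinone.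

**Compound list**
1 | 2-methylbenzene-1,4-diol | Cc1cc(O)ccc1O | starting material
2 | 2-methyl-4-(triisopropylsilyloxy)phenol | Cc1cc(O[Si](C(C)C)(C(C)C)C(C)C)ccc1O | intermediate
3 | 3,3,3-triethoxyprop-1-ene (triethyl orthoacrylate) | C=CC(OCC)(OCC)OCC | starting material
4 | 2,2-diethoxy-8-methyl-6-(triisopropylsilyloxy)chromane | CCOC1(OCC)CCc2cc(O[Si](C(C)C)(C(C)C)C(C)C)cc(C)c2O1 | intermediate
5 | 8-methyl-6-(triisopropylsilyloxy)chroman-2-one | O=C1CCc2cc(O[Si](C(C)C)(C(C)C)C(C)C)cc(C)c2O1 | intermediate
6 | diphenyl 8-methyl-6-(triisopropylsilyloxy)-4H-chromen-2-yl phosphate | O=P(Oc1ccccc1)(Oc1ccccc1)OC1=CCc2cc(O[Si](C(C)C)(C(C)C)C(C)C)cc(C)c2O1 | intermediate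
7 | trimethyl[8-methyl-6-(triisopropylsilyloxy)-4H-chromen-2-yl]stannane | C[Sn](C)(C)C1=CCc2cc(O[Si](C(C)C)(C(C)C)C(C)C)cc(C)c2O1 | intermediate
8 | 5-bromo-2-methylpent-2-ene | CC(C)=CCCBr | starting material
9 | (2E)-5-bromo-2-methylpent-2-en-1-ol | OC/C(C)=C/CCBr | intermediate
10 | (2E)-1,5-dibromo-2-methylpent-2-ene | BrC/C(C)=C/CCBr | intermediate
11 | geraniol, (2E)-3,7-dimethylocta-2,6-dien-1-ol | CC(C)=CCC/C(C)=C/CO | starting material
12 | [(2S,3S)-3-methyl-3-(4-methylpent-3-en-1-yl)oxiran-2-yl]methanol | CC(C)=CCC[C@]1(C)O[C@H]1CO | intermediate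
13 | (2R,3S)-2-(chloromethyl)-3-methyl-3-(4-methylpent-3-en-1-yl)oxirane | CC(C)=CCC[C@]1(C)O[C@H]1CCl | intermediate
14 | (3S)-3,7-dimethyloct-6-en-1-yn-3-ol | CC(C)=CCC[C@](C)(O)C#C | intermediate
15 | {[(3S)-3,7-dimethyloct-6-en-1-yn-3-yl]oxy}triethylsilane | CC(C)=CCC[C@](C)(O[Si](CC)(CC)CC)C#C | intermediate
16 | chloridobis(cyclopentadienyl)[(1E,3S)-3,7-dimethyl-3-(triethylsilyloxy)octa-1,6-dien-1-yl]zirconium | CC(C)=CCC[C@](C)(O[Si](CC)(CC)CC)/C=C/[Zr](Cl)(C1C=CC=C1)C1C=CC=C1 | intermediate
17 | (3E,6E,8S)-1-bromo-4,8,12-trimethyl-8-(triethylsilyloxy)trideca-3,6,11-triene | CC(C)=CCC[C@](C)(O[Si](CC)(CC)CC)/C=C/C/C(C)=C/CCBr | intermediate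
18 | (3E,6E,8S)-1-iodo-4,8,12-trimethyl-8-(triethylsilyloxy)trideca-3,6,11-triene | CC(C)=CCC[C@](C)(O[Si](CC)(CC)CC)/C=C/C/C(C)=C/CCI | intermediate
19 | [(3E,6E,8S)-4,8,12-trimethyl-8-(triethylsilyloxy)trideca-3,6,11-trien-1-yl]lithium | CC(C)=CCC[C@](C)(O[Si](CC)(CC)CC)/C=C/C/C(C)=C/CC[Li] | intermediate
20 | [8-methyl-6-(triisopropylsilyloxy)-4H-chromen-2-yl]lithium | [Li]C1=CCc2cc(O[Si](C(C)C)(C(C)C)C(C)C)cc(C)c2O1 | intermediate
21 | lithium [(3E,6E,8S)-4,8,12-trimethyl-8-(triethylsilyloxy)trideca-3,6,11-trien-1-yl][8-methyl-6-(triisopropylsilyloxy)-4H-chromen-2-yl]cuprate | [Li+].CC(C)=CCC[C@](C)(O[Si](CC)(CC)CC)/C=C/C/C(C)=C/CC[Cu-]C1=CCc2cc(O[Si](C(C)C)(C(C)C)C(C)C)cc(C)c2O1 | intermediate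
22 | lithium 2-[(2Z,6E,9E,11S)-3-cuprio-7,11,15-trimethyl-11-(triethylsilyloxy)hexadeca-2,6,9,14-tetraen-1-yl]-6-methyl-4-(triisopropylsilyloxy)phenolate | CC(C)=CCC[C@](C)(O[Si](CC)(CC)CC)/C=C/C/C(C)=C/CC/C([Cu])=C/Cc1cc(O[Si](C(C)C)(C(C)C)C(C)C)cc(C)c1O[Li] | intermediate
23 | 2-[(2E,6E,9E,11S)-3,7,11,15-tetramethyl-11-(triethylsilyloxy)hexadeca-2,6,9,14-tetraen-1-yl]-6-methyl-4-(triisopropylsilyloxy)phenol | CC(C)=CCC[C@](C)(O[Si](CC)(CC)CC)/C=C/C/C(C)=C/CC/C(C)=C/Cc1cc(O[Si](C(C)C)(C(C)C)C(C)C)cc(C)c1O | intermediate
24 | 2-[(2E,6E,9E,11S)-11-hydroxy-3,7,11,15-tetramethylhexadeca-2,6,9,14-tetraen-1-yl]-6-methylbenzene-1,4-diol | CC(C)=CCC[C@](C)(O)/C=C/C/C(C)=C/CC/C(C)=C/Cc1cc(O)cc(C)c1O | target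

**Step count**
Total: 14 steps (aryl half 4, C6 linker 2, left half 6, union and deprotection 2). Longest linear sequence: 8 steps (steps 7–14, from geraniol).

**Steps most likely to fail**

1. Step 13 (proposed new method). Possible failure processes:
- α-elimination or protonation of the lithiated chromene before the cuprate forms;
- ligand scrambling, so that a chromenyl group migrates instead of the alkyl group;
- thermal decay of the alkylcopper species before migration;
- O-methylation of the phenoxide.

Fallback (known chemistry; sets out from 18 and 6, returns at 23): iodide 18 is lithiated (t-BuLi, Et2O, −78 °C) and trapped with B-methoxy-9-BBN to give lithium 9-methoxy-9-[(3E,6E,8S)-4,8,12-trimethyl-8-(triethylsilyloxy)trideca-3,6,11-trien-1-yl]-9-boranuidabicyclo[3.3.1]nonane F1. This is used at once in a B-alkyl Suzuki–Miyaura coupling with ketene acetal phosphate 6 (PdCl2(dppf), aq. Cs2CO3, DMF, rt), a known reaction of lactone-derived enol phosphates, which forms the same C4'–C3' bond and gives 2-[(3E,6E,8S)-4,8,12-trimethyl-8-(triethylsilyloxy)trideca-3,6,11-trien-1-yl]-8-methyl-6-(triisopropylsilyloxy)-4H-chromene F2. Nickel-catalysed Grignard opening of the enol ether C–O bond (MeMgBr, NiCl2(PPh3)2, PhMe, 80 °C) goes with retention at the alkenyl carbon, so the methyl group ends up cis to C1' and the phenol is freed, giving 23 after aqueous work-up.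

2. Step 3. Possible failure processes: fragmentation of the aryl lactone enolate to a ketene phenoxide, or C- instead of O-phosphorylation, so that no ketene acetal phosphate is obtained.

Fallback (sets out from 5, returns at 7, bypassing steps 3 and 4): lactone 5 is reduced with DIBAL-H (CH2Cl2, −78 °C) to 8-methyl-6-(triisopropylsilyloxy)chroman-2-ol F3. The lactol is converted with PhSO2H and CaCl2 (CH2Cl2, rt) into 8-methyl-2-(phenylsulfonyl)-6-(triisopropylsilyloxy)chromane F4. Deprotonation α to the sulfone (n-BuLi, THF, −78 °C) and quenching with Me3SnCl gives 8-methyl-2-(phenylsulfonyl)-2-(trimethylstannyl)-6-(triisopropylsilyloxy)chromane F5, which loses benzenesulfinate on warming with i-Pr2NEt to give stannane 7. This is the known 2-sulfonyl cyclic ether route to α-stannyl enol ethers.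

3. Step 11. Possible failure processes: slow zirconium-to-palladium transmetalation, with loss of regiochemical or geometric integrity in the π-allylpalladium intermediate (branched coupling, E/Z scrambling of the C6'=C7' alkene), or reduction of the allylic bromide by excess hydride.

Fallback (sets out from 15, returns at 17): the alkyne is hydrostannylated under palladium catalysis (Bu3SnH, PdCl2(PPh3)2 cat., THF, rt) to tributyl[(1E,3S)-3,7-dimethyl-3-(triethylsilyloxy)octa-1,6-dien-1-yl]stannane F6. This is purified to geometric homogeneity and then joined to the allylic bromide terminus of 10 by Stille coupling (Pd2(dba)3, AsPh3, NMP, rt) to give 17. This replaces the one-pot zirconium chemistry by an isolated, configurationally defined alkenylmetal and a different cross-coupling manifold.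

**Further compounds**
F1 | step 13 | lithium 9-methoxy-9-[(3E,6E,8S)-4,8,12-trimethyl-8-(triethylsilyloxy)trideca-3,6,11-trien-1-yl]-9-boranuidabicyclo[3.3.1]nonane | [Li+].CC(C)=CCC[C@](C)(O[Si](CC)(CC)CC)/C=C/C/C(C)=C/CC[B-]1(OC)C2CCCC1CCC2
F2 | step 13 | 2-[(3E,6E,8S)-4,8,12-trimethyl-8-(triethylsilyloxy)trideca-3,6,11-trien-1-yl]-8-methyl-6-(triisopropylsilyloxy)-4H-chromene | CC(C)=CCC[C@](C)(O[Si](CC)(CC)CC)/C=C/C/C(C)=C/CCC1=CCc2cc(O[Si](C(C)C)(C(C)C)C(C)C)cc(C)c2O1
F3 | step 3 | 8-methyl-6-(triisopropylsilyloxy)chroman-2-ol (racemic at C2) | OC1CCc2cc(O[Si](C(C)C)(C(C)C)C(C)C)cc(C)c2O1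
F4 | step 3 | 8-methyl-2-(phenylsulfonyl)-6-(triisopropylsilyloxy)chromane (racemic at C2) | O=S(=O)(c1ccccc1)C1CCc2cc(O[Si](C(C)C)(C(C)C)C(C)C)cc(C)c2O1
F5 | step 3 | 8-methyl-2-(phenylsulfonyl)-2-(trimethylstannyl)-6-(triisopropylsilyloxy)chromane (racemic at C2) | C[Sn](C)(C)C1(S(=O)(=O)c2ccccc2)CCc2cc(O[Si](C(C)C)(C(C)C)C(C)C)cc(C)c2O1
F6 | step 11 | tributyl[(1E,3S)-3,7-dimethyl-3-(triethylsilyloxy)octa-1,6-dien-1-yl]stannane | CC(C)=CCC[C@](C)(O[Si](CC)(CC)CC)/C=C/[Sn](CCCC)(CCCC)CCCC
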